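A direct plan would cut both diaryl ether bonds as copper-mediated Ullmann couplings of a phenol with the benzyl ether of 5-bromoeugenol (A1): eugenol would give the protected dimer A2, debenzylation the dimer phenol A3, a second coupling with A1 the protected trimer A4, and a last debenzylation the target. Its weakest steps would be:
- the second ether coupling, where a phenoxide flanked by two ortho oxygen substituents must displace bromide next to an ortho alkoxy group, so reduction and homocoupling of A1 would compete;
- both couplings as such, because hot carbonate with copper would move the allyl double bonds into conjugation;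
- the debenzylations, since three alkenes exclude hydrogenolysis and Lewis acids would endanger the methyl ethers.

Rings B and C are the same unit, a 5-allyl-3-methoxy-1,2-phenylene whose C1 and C2 both carry oxygen. The route treats each as 5-allyl-3-methoxybenzyne and lets it insert into the O–B bond of an aryl pinacol borate: the aryloxide adds at C1, remote from the C3 methoxy group, and the C2 carbanion takes up boron, so one event forms the hindered ether bond and places the next oxygen. An N-oxide then moves boron from carbon to oxygen and regenerates a borate, so both insertions run in a single flask starting from eugenol. No metal-mediated ether coupling, no hot base and no phenol protecting group occur, and every allyl group arrives intact from eugenol.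

Key step: step 3

Remark: the target has no stereocentre, so no step has to set or preserve a configuration; the aryl pinacol borates are assumed to be moisture-sensitive and are therefore made and used without isolation.

Step 1
Reactants: 1 eugenol (4-allyl-2-methoxyphenol)
Product: 2 4-allyl-2-bromo-6-methoxyphenol
Conditions: NBS (1.0 equiv), i-Pr2NH (0.1 equiv), CH2Cl2, 0 °C, dark
Reagents that add atoms: N-bromosuccinimide, O=C1CCC(=O)N1Br
Why: Amine-catalysed ortho-bromination of a phenol (electrophilic aromatic substitution by an N-bromoamine hydrogen-bonded to the OH) should take the only free ortho position, while the unactivated terminal alkene reacts much more slowly with NBS in the dark at 0 °C.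

Step 2
Reactants: 2 4-allyl-2-bromo-6-methoxyphenol
Product: 5 4-allyl-2-methoxy-6-(trimethylsilyl)phenyl trifluoromethanesulfonate, via aryl trimethylsilyl ether 3 (not isolated), via lithium 2-silylphenolate 4 (not isolated)
Conditions: HMDS (0.6 equiv), THF, 65 °C, then evaporation; n-BuLi (1.1 equiv), THF, −78 °C; Tf2O (1.2 equiv), −78 → 0 °C
Reagents that add atoms: hexamethyldisilazane, C[Si](C)(C)N[Si](C)(C)C; trifluoromethanesulfonic anhydride, O=S(=O)(OS(=O)(=O)C(F)(F)F)C(F)(F)F
Why: This is the standard one-pot preparation of a 2-silylaryl triflate aryne precursor, namely O-silylation, bromine–lithium exchange (much faster at −78 °C than deprotonation of the allylic CH2), 1,3 O→C silyl shift (retro-Brook rearrangement) to phenolate 4 and O-triflation.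

Step 3
Reactants: 1 eugenol (4-allyl-2-methoxyphenol); 5 4-allyl-2-methoxy-6-(trimethylsilyl)phenyl trifluoromethanesulfonate (two charges)
Product: 10 2-{4-allyl-2-[4-allyl-2-(4-allyl-2-methoxyphenoxy)-6-methoxyphenoxy]-6-methoxyphenyl}-4,4,5,5-tetramethyl-1,3,2-dioxaborolane, via eugenyl pinacol borate 6 (not isolated), via 5-allyl-3-methoxybenzyne 7 (not isolated), via dimer arylboronate 8 (not isolated), via dimer pinacol borate 9 (not isolated)
Conditions: HBpin (1.05 equiv), toluene, 60 °C, then evaporation; 5 (1.0 equiv, slow addition), KF (1.5 equiv), 18-crown-6 (1.5 equiv), THF, 0 °C → rt; Me3NO (anhydrous, in portions until 8 is consumed by TLC), rt, then evaporation of NMe3 and THF; 5 (1.3 equiv, slow addition), KF (2 equiv), 18-crown-6 (2 equiv), THF, 0 °C → rt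
Reagents that add atoms: pinacolborane, CC1(C)OBOC1(C)C; trimethylamine N-oxide, C[N+](C)(C)[O-]
Why: Proposed new method: after catalyst-free dehydrogenative O-borylation of 1 to borate 6, fluoride desilylates 5 with loss of triflate to aryne 7 and also adds to boron of 6, so that the eugenyl oxide becomes available as a fluoroborate-bound or free aryloxide. This aryloxide adds to the aryne carbon remote from OMe (C1), because the σ-withdrawing C3 methoxy group distorts the triple bond towards a flatter, more electrophilic C1 and stabilises the carbanion that develops at C2 (the regiochemistry that 3-methoxybenzyne shows with heteroatom nucleophiles in general), and the C2 carbanion is captured by the boron electrophile held in the same ion pair (F–Bpin or a second molecule of 6), a net σ-insertion of the aryne into the O–B bond that gives 8 and stops there because 8 has a C–B and no O–B bond. Trimethylamine N-oxide then attacks boron of 8 and triggers the 1,2-shift of the aryl group from boron to oxygen (the known N-oxide oxidation of arylboronates, stopped at borate 9 because water is absent), and once trimethylamine has been stripped off, a second charge of 5 and fluoride repeats the insertion on 9, the higher homologue of 6, to give 10. The closest known reaction types are the fluoride-induced O-arylation of phenols (2,6-disubstituted ones included) with 2-silylaryl triflates, the σ-insertion of arynes into N–Si and S–Sn bonds, and three-component aryne couplings in which the aryl anion is trapped by CO2. No ring is closed and no stereocentre is formed. The step needs boron and not a proton to quench each carbanion, which the absence of any O–H group and the use of THF in place of acetonitrile should secure, and it needs each aryne to meet only a borate, which adding the N-oxide after the first charge of 5 is spent and removing the amine before the second should secure, while boron-free side products of the first insertion are inert in the later stages and leave at the chromatography of 10.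

Step 4
Reactants: 10 2-{4-allyl-2-[4-allyl-2-(4-allyl-2-methoxyphenoxy)-6-methoxyphenoxy]-6-methoxyphenyl}-4,4,5,5-tetramethyl-1,3,2-dioxaborolane
Product: 12 4-allyl-2-[4-allyl-2-(4-allyl-2-methoxyphenoxy)-6-methoxyphenoxy]-6-methoxyphenol (target), via trimer pinacol borate 11 (not isolated)
Conditions: Me3NO (1.5 equiv), THF, rt → 50 °C; then aq NH4Cl
Reagents that add atoms: trimethylamine N-oxide, C[N+](C)(C)[O-]
Why: N-oxide oxidation of an arylboronic ester (attack of the N-oxide oxygen on boron, 1,2-aryl shift to oxygen with loss of trimethylamine) followed by hydrolysis of borate 11 should free the phenol under conditions that leave the three allyl groups and the aryl ethers untouched.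

**Compound list**
1 | eugenol (4-allyl-2-methoxyphenol) | C=CCc1ccc(O)c(OC)c1 | starting material
2 | 4-allyl-2-bromo-6-methoxyphenol | C=CCc1cc(Br)c(O)c(OC)c1 | intermediate
3 | (4-allyl-2-bromo-6-methoxyphenoxy)trimethylsilane | C=CCc1cc(Br)c(O[Si](C)(C)C)c(OC)c1 | intermediate (not isolated)
4 | lithium 4-allyl-2-methoxy-6-(trimethylsilyl)phenolate | C=CCc1cc([Si](C)(C)C)c([O-])c(OC)c1.[Li+] | intermediate (not isolated)
5 | 4-allyl-2-methoxy-6-(trimethylsilyl)phenyl trifluoromethanesulfonate | C=CCc1cc([Si](C)(C)C)c(OS(=O)(=O)C(F)(F)F)c(OC)c1 | intermediate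
6 | 2-(4-allyl-2-methoxyphenoxy)-4,4,5,5-tetramethyl-1,3,2-dioxaborolane (eugenyl pinacol borate) | C=CCc1ccc(OB2OC(C)(C)C(C)(C)O2)c(OC)c1 | intermediate (not isolated)
7 | 5-allyl-3-methoxybenzyne (5-allyl-3-methoxy-1,2-didehydrobenzene) | C=CCC1=CC#CC(OC)=C1 | intermediate (not isolated)
8 | 2-[4-allyl-2-(4-allyl-2-methoxyphenoxy)-6-methoxyphenyl]-4,4,5,5-tetramethyl-1,3,2-dioxaborolane | C=CCc1ccc(Oc2cc(CC=C)cc(OC)c2B3OC(C)(C)C(C)(C)O3)c(OC)c1 | intermediate (not isolated)
9 | 2-[4-allyl-2-(4-allyl-2-methoxyphenoxy)-6-methoxyphenoxy]-4,4,5,5-tetramethyl-1,3,2-dioxaborolane | C=CCc1ccc(Oc2cc(CC=C)cc(OC)c2OB3OC(C)(C)C(C)(C)O3)c(OC)c1 | intermediate (not isolated)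
10 | 2-{4-allyl-2-[4-allyl-2-(4-allyl-2-methoxyphenoxy)-6-methoxyphenoxy]-6-methoxyphenyl}-4,4,5,5-tetramethyl-1,3,2-dioxaborolane | C=CCc1ccc(Oc2cc(CC=C)cc(OC)c2Oc2cc(CC=C)cc(OC)c2B3OC(C)(C)C(C)(C)O3)c(OC)c1 | intermediate
11 | 2-{4-allyl-2-[4-allyl-2-(4-allyl-2-methoxyphenoxy)-6-methoxyphenoxy]-6-methoxyphenoxy}-4,4,5,5-tetramethyl-1,3,2-dioxaborolane | C=CCc1ccc(Oc2cc(CC=C)cc(OC)c2Oc2cc(CC=C)cc(OC)c2OB3OC(C)(C)C(C)(C)O3)c(OC)c1 | intermediate (not isolated)
12 | 4-allyl-2-[4-allyl-2-(4-allyl-2-methoxyphenoxy)-6-methoxyphenoxy]-6-methoxyphenol (achiral) | C=CCc1ccc(Oc2cc(CC=C)cc(OC)c2Oc2cc(CC=C)cc(OC)c2O)c(OC)c1 | target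

Total step count: 4. Longest linear sequence: 4 steps (1 → 2 → 5 → 10 → 12); eugenol enters a second time in step 3.

Steps most likely to fail:

Step 3 (capture of an aryl anion by a proton instead of boron, fluoride held back by boron so that aryne formation stalls, or interception of the second aryne charge by residual amine or N-oxide). The fallback would set out from 1 and 2 and use known chemistry only. Bromide 2 would be protected as its methoxymethyl ether, 5-allyl-1-bromo-3-methoxy-2-(methoxymethoxy)benzene F1 (MOMCl, i-Pr2NEt, CH2Cl2). An Ullmann ether synthesis with 1 (CuI, N,N-dimethylglycine, Cs2CO3, dioxane, 90 °C) would give the protected dimer 5-allyl-1-(4-allyl-2-methoxyphenoxy)-3-methoxy-2-(methoxymethoxy)benzene F2. HCl in MeOH would free the phenol 4-allyl-2-(4-allyl-2-methoxyphenoxy)-6-methoxyphenol F3. Its palladium-catalysed C–O coupling with a second portion of F1 (Pd(OAc)2, tBuXPhos, K3PO4, toluene, 100 °C) would give the protected trimer 5-allyl-1-[4-allyl-2-(4-allyl-2-methoxyphenoxy)-6-methoxyphenoxy]-3-methoxy-2-(methoxymethoxy)benzene F4. HCl in MeOH would then return the route at the target 12.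

Step 1 (competing addition of electrophilic bromine to the terminal alkene). The fallback would set out from 1 and use bromine itself as a temporary protection of the alkene. Br2 (2 equiv, CH2Cl2, 0 °C) would give the racemic tribromide 2-bromo-4-(2,3-dibromopropyl)-6-methoxyphenol F5. Zinc dust in AcOH/EtOH would restore the allyl group by reductive elimination of the vicinal dibromide and return the route at 2.

Step 2 (deprotonation of the benzylic and allylic CH2 by the organolithium, or an incomplete O→C silyl shift before triflation). The fallback would set out from 2 and form the C–Si bond from an arylmagnesium on a protected phenol. The methoxymethyl ether already described as F1 (MOMCl, i-Pr2NEt, CH2Cl2) would be converted into its Grignard reagent (Mg turnings, LiCl, THF, rt) and quenched with Me3SiCl to give [5-allyl-3-methoxy-2-(methoxymethoxy)phenyl]trimethylsilane F6. PPTS in MeOH at 50 °C would free 4-allyl-2-methoxy-6-(trimethylsilyl)phenol F7. Tf2O with pyridine in CH2Cl2 at 0 °C would then return the route at 5.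

Further compounds
F1 | step 3 | 5-allyl-1-bromo-3-methoxy-2-(methoxymethoxy)benzene | C=CCc1cc(Br)c(OCOC)c(OC)c1
F2 | step 3 | 5-allyl-1-(4-allyl-2-methoxyphenoxy)-3-methoxy-2-(methoxymethoxy)benzene | C=CCc1ccc(Oc2cc(CC=C)cc(OC)c2OCOC)c(OC)c1
F3 | step 3 | 4-allyl-2-(4-allyl-2-methoxyphenoxy)-6-methoxyphenol | C=CCc1ccc(Oc2cc(CC=C)cc(OC)c2O)c(OC)c1
F4 | step 3 | 5-allyl-1-[4-allyl-2-(4-allyl-2-methoxyphenoxy)-6-methoxyphenoxy]-3-methoxy-2-(methoxymethoxy)benzene | C=CCc1ccc(Oc2cc(CC=C)cc(OC)c2Oc2cc(CC=C)cc(OC)c2OCOC)c(OC)c1
F5 | step 1 | 2-bromo-4-(2,3-dibromopropyl)-6-methoxyphenol (racemic) | BrCC(Br)Cc1cc(Br)c(O)c(OC)c1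
F6 | step 2 | [5-allyl-3-methoxy-2-(methoxymethoxy)phenyl]trimethylsilane | C=CCc1cc([Si](C)(C)C)c(OCOC)c(OC)c1
F7 | step 2 | 4-allyl-2-methoxy-6-(trimethylsilyl)phenol | C=CCc1cc([Si](C)(C)C)c(O)c(OC)c1
A1 | direct plan | 5-allyl-2-(benzyloxy)-1-bromo-3-methoxybenzene | C=CCc1cc(Br)c(OCc2ccccc2)c(OC)c1
A2 | direct plan | 5-allyl-1-(4-allyl-2-methoxyphenoxy)-2-(benzyloxy)-3-methoxybenzene | C=CCc1ccc(Oc2cc(CC=C)cc(OC)c2OCc2ccccc2)c(OC)c1
A3 | direct plan | 4-allyl-2-(4-allyl-2-methoxyphenoxy)-6-methoxyphenol | C=CCc1ccc(Oc2cc(CC=C)cc(OC)c2O)c(OC)c1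
A4 | direct plan | 5-allyl-1-[4-allyl-2-(4-allyl-2-methoxyphenoxy)-6-methoxyphenoxy]-2-(benzyloxy)-3-methoxybenzene | C=CCc1ccc(Oc2cc(CC=C)cc(OC)c2Oc2cc(CC=C)cc(OC)c2OCc2ccccc2)c(OC)c1
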